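The plan rests on cutting the eremophilane bicycle back to an acyclic C15 chain at three bonds: C6–C7, C5–C10 and the bond from C5 to its methyl group. A fungal aristolochene synthase makes all three in one operation from (2E,6E)-farnesyl diphosphate and so delivers rings A and B, the cis methyl pair on C4 and C5 and the C7 isopropenyl group of the target in the correct absolute configuration. The precursor is the all-E allylic diphosphate, one step from the commercial bromide. Oxygen is then added at C8, C3 and C9, the ring fusion is set trans by dissolving-metal reduction, and the two unsaturated acids are attached last.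

Key step: step 2

Remark on numbering: eremophilane numbering is used (methyl groups on C4 and C5, isopropenyl on C7, ketone at C8, ring-fusion CH at C10). The same numbers are carried back onto 2 and 3, so that C6 is the diphosphate-bearing carbon of 2. β is the face of the C5 methyl group and α the opposite face. Read this way the target is (3R,4R,5R,7S,9S,10R): trans-fused, with the 3α- and 9α-acyloxy groups and the 7α-isopropenyl group all equatorial.

Assumption: P450 BM3 hydroxylation of a ring A methylene in decalin terpenoids is an established reaction type, but no variant is on record for C3 of this skeleton. The hydroxylation step assumes that a screen of an active-site mutant panel on the C8 enone supplies a 3α-selective variant.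

Step 1
Reactants: 1 (2E,6E)-farnesyl bromide
Product: 2 (2E,6E)-farnesyl diphosphate (handled as the tris(ammonium) salt)
Conditions: (n-Bu4N)3HP2O7 (2 equiv), MeCN, rt; then Dowex 50W-X8 (NH4+ form), aq NH4HCO3/i-PrOH; cellulose chromatography
Reagents that add atoms: tris(tetrabutylammonium) hydrogen diphosphate, CCCC[N+](CCCC)(CCCC)CCCC.CCCC[N+](CCCC)(CCCC)CCCC.CCCC[N+](CCCC)(CCCC)CCCC.OP(=O)([O-])OP(=O)([O-])[O-]
Why: Direct SN2 displacement of the primary allylic bromide by the diphosphate trianion in a dipolar aprotic solvent should outrun SN2' attack at the hindered C3 terminus, so both E double bonds are carried over unchanged.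

Step 2
Reactants: 2 (2E,6E)-farnesyl diphosphate
Product: 4 (+)-aristolochene [(4S,5R,7S)-eremophila-9,11-diene], via germacrene A 3 (not isolated)
Conditions: aristolochene synthase (recombinant, Aspergillus terreus gene expressed in E. coli), MgCl2 (5 mM), Tris·HCl buffer pH 7.5, glycerol, pentane overlay, 30 °C
Reagents that add atoms: none
Why: Magnesium-assisted ionisation of the allylic diphosphate in the active site gives the farnesyl cation, which the C7=C11 double bond captures at C6 to form the C6–C7 bond and the ten-membered ring (Markovnikov closure, C7 in the ring and the cationic C11 outside it), and proton loss from a C11 methyl group then gives enzyme-bound (S)-germacrene A 3. Reprotonation at C1 of the C1=C10 bond lets the C4=C5 bond attack C10 through C5 across the chair–chair folded ring, a transannular closure (6-endo for ring A, 6-exo for ring B) that forms C5–C10 and both six-membered rings; a 1,2-hydride shift from C5 to C4, a 1,2-methyl shift from C10 to C5 and loss of a proton from C9 complete the cascade. The closest known reaction type is the cation–olefin cascade of a class one terpene cyclase, and this is the native reaction of the enzyme on its native substrate. C7 is fixed by the face of the C7=C11 bond that the folded chain presents to C6 in the active site, and C4 and C5 are fixed by the two antiperiplanar 1,2-shifts on the enzyme-held bicyclic cation: the hydride arrives at C4 on the α face and the methyl at C5 on the β face, which leaves the two methyl groups cis. The step needs fidelity at three branch points (no release of 3, no quenching of the bicyclic cation before the shifts, proton loss from C9 and not from C1), and this is secured by the contour of the active site together with the all-E geometry of 2, which permits only the productive fold.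

Step 3
Reactants: 4 (+)-aristolochene
Product: 5 (4S,5R,7S)-eremophila-9,11-dien-8-one
Conditions: t-BuOOH (70% in water, 4 equiv), Rh2(cap)4 (dirhodium tetracaprolactamate, 1 mol %), ClCH2CH2Cl, 40 °C, stopped before full conversion
Reagents that add atoms: tert-butyl hydroperoxide, CC(C)(C)OO
Why: In this radical allylic C–H oxidation the C8 methylene next to the CH end of the trisubstituted C9=C10 bond should react first, because it gives the allyl radical with a tertiary terminus (the positional preference that turns valencene into nootkatone), while the isopropenyl group and the C7 stereocentre are expected to survive if the run is stopped early.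

Step 4
Reactants: 5 (4S,5R,7S)-eremophila-9,11-dien-8-one
Product: 6 (3R,4R,5R,7S)-3-hydroxyeremophila-9,11-dien-8-one (3α-OH; trans to the C4 methyl)
Conditions: P450 BM3 variant picked from a panel of active-site mutants (residues 78, 87 and 328 varied; E. coli lysate), NADP+ (cat.), phosphite dehydrogenase, Na2HPO3, air, KH2PO4/K2HPO4 buffer pH 8.0, 2% DMSO, 25 °C
Reagents that add atoms: dioxygen, O=O
Why: P450-catalysed C–H hydroxylation (hydrogen abstraction by the iron-oxo species and oxygen rebound with retention) should reach ring A when the polar C8 carbonyl end is held away from the heme, as in the C3 hydroxylation of sclareolide-type decalins by variants of this enzyme, and the exposed equatorial 3α hydrogen on the face away from the axial C5 methyl sets C3 as R.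

Step 5
Reactants: 6 (3R,4R,5R,7S)-3-hydroxyeremophila-9,11-dien-8-one
Product: 7 (3R,4R,5R,7S)-3-(tert-butyldimethylsilyloxy)eremophila-9,11-dien-8-one
Conditions: TBSCl (1.5 equiv), imidazole (3 equiv), DMF, rt
Reagents that add atoms: tert-butyldimethylsilyl chloride, CC(C)(C)[Si](C)(C)Cl
Why: Silyl ether formation at the equatorial secondary alcohol is routine, creates no stereocentre, and uses a base too weak to enolise the C8 ketone toward C7.

Step 6
Reactants: 7 (3R,4R,5R,7S)-3-(tert-butyldimethylsilyloxy)eremophila-9,11-dien-8-one
Product: 9 (3R,4R,5R,7S,9S,10R)-3-(tert-butyldimethylsilyloxy)-9-hydroxyeremophil-11-en-8-one (9α-OH; trans-fused), via lithium enolate 8 (not isolated)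
Conditions: Li (2.2 equiv), NH3(l)/THF, t-BuOH (1.0 equiv), −78 °C; isoprene; NH3 evaporated; then 2-(phenylsulfonyl)-3-phenyloxaziridine (1.5 equiv), THF, −78 °C; aq NH4Cl
Reagents that add atoms: 2-(phenylsulfonyl)-3-phenyloxaziridine, O=S(=O)(c1ccccc1)N1OC1c1ccccc1
Why: Dissolving-metal reduction of the octalone protonates C10 axially on the α face (anti to the angular C5 methyl), which gives the trans ring fusion (10R) and the C8–C9 enolate 8 regiospecifically, and Davis enolate oxidation should then deliver oxygen to C9 from the same α face, because the β trajectory is 1,3-diaxial to the C5 methyl, so the new hydroxyl is equatorial (9S).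

Step 7
Reactants: 9 (3R,4R,5R,7S,9S,10R)-3-(tert-butyldimethylsilyloxy)-9-hydroxyeremophil-11-en-8-one; 10 (E)-3-methylpent-2-enoic acid
Product: 11 (3R,4R,5R,7S,9S,10R)-3-(tert-butyldimethylsilyloxy)-9-[(E)-3-methylpent-2-enoyloxy]eremophil-11-en-8-one
Conditions: DCC (1.5 equiv), DMAP (0.2 equiv), CH2Cl2, 0 °C to rt
Reagents that add atoms: none
Why: Steglich esterification acylates the oxygen of the secondary α-ketol without breaking a bond at C9, so the equatorial 9S configuration and the E geometry of the enoate are expected to be retained.

Step 8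
Reactants: 11 (3R,4R,5R,7S,9S,10R)-3-(tert-butyldimethylsilyloxy)-9-[(E)-3-methylpent-2-enoyloxy]eremophil-11-en-8-one
Product: 12 (3R,4R,5R,7S,9S,10R)-3-hydroxy-9-[(E)-3-methylpent-2-enoyloxy]eremophil-11-en-8-one
Conditions: HF·pyridine, pyridine, THF, 0 °C to rt
Reagents that add atoms: none
Why: Buffered fluoride desilylation attacks silicon only and should leave the ester, the ketone with its two epimerisable α-centres and the isopropenyl group untouched.

Step 9
Reactants: 12 (3R,4R,5R,7S,9S,10R)-3-hydroxy-9-[(E)-3-methylpent-2-enoyloxy]eremophil-11-en-8-one; 13 angelic acid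
Product: 15 CNP0301161.1 [(3R,4R,5R,7S,9S,10R)-3-angeloyloxy-9-[(E)-3-methylpent-2-enoyloxy]eremophil-11-en-8-one], via angelic 2,4,6-trichlorobenzoic anhydride 14 (not isolated)
Conditions: 13 (4 equiv), 2,4,6-trichlorobenzoyl chloride (4 equiv), Et3N (4 equiv), toluene, rt; then 12, toluene, 75 °C
Reagents that add atoms: none
Why: Yamaguchi-type acylation by the preformed mixed anhydride 14 without a nucleophilic catalyst is the established way to attach an angelate without Z to E isomerisation to the tiglate, and C3 keeps its configuration because its C–O bond is not broken.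

Compound list
1 | (2E,6E)-farnesyl bromide | CC(C)=CCC/C(C)=C/CC/C(C)=C/CBr | starting material
2 | (2E,6E)-farnesyl diphosphate (tris(ammonium) salt in practice; drawn as the free acid) | CC(C)=CCC/C(C)=C/CC/C(C)=C/COP(=O)(O)OP(=O)(O)O | intermediate
3 | (S)-germacrene A [(7S)-germacra-1(10)E,4E,11-triene], enzyme-bound | C=C(C)[C@@H]1C/C=C(C)/CC/C=C(C)/CC1 | intermediate
4 | (+)-aristolochene [(4S,5R,7S)-eremophila-9,11-diene] | C=C(C)[C@@H]1C[C@]2(C)[C@@H](C)CCCC2=CC1 | intermediate
5 | (4S,5R,7S)-eremophila-9,11-dien-8-one | C=C(C)[C@@H]1C[C@]2(C)[C@@H](C)CCCC2=CC1=O | intermediate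
6 | (3R,4R,5R,7S)-3-hydroxyeremophila-9,11-dien-8-one (3α-OH) | C=C(C)[C@@H]1C[C@]2(C)[C@@H](C)[C@H](O)CCC2=CC1=O | intermediate
7 | (3R,4R,5R,7S)-3-(tert-butyldimethylsilyloxy)eremophila-9,11-dien-8-one | C=C(C)[C@@H]1C[C@]2(C)[C@@H](C)[C@H](O[Si](C)(C)C(C)(C)C)CCC2=CC1=O | intermediate
8 | lithium C8–C9 enolate of the trans-fused (10α-H) 3α-(tert-butyldimethylsilyloxy)eremophil-11-en-8-one | C=C(C)[C@@H]1C[C@]2(C)[C@@H](C)[C@H](O[Si](C)(C)C(C)(C)C)CC[C@H]2C=C1[O-].[Li+] | intermediate
9 | (3R,4R,5R,7S,9S,10R)-3-(tert-butyldimethylsilyloxy)-9-hydroxyeremophil-11-en-8-one | C=C(C)[C@@H]1C[C@]2(C)[C@@H](C)[C@H](O[Si](C)(C)C(C)(C)C)CC[C@H]2[C@H](O)C1=O | intermediate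
10 | (E)-3-methylpent-2-enoic acid | CC/C(C)=C/C(=O)O | starting material
11 | (3R,4R,5R,7S,9S,10R)-3-(tert-butyldimethylsilyloxy)-9-[(E)-3-methylpent-2-enoyloxy]eremophil-11-en-8-one | C=C(C)[C@@H]1C[C@]2(C)[C@@H](C)[C@H](O[Si](C)(C)C(C)(C)C)CC[C@H]2[C@H](OC(=O)/C=C(\C)CC)C1=O | intermediate
12 | (3R,4R,5R,7S,9S,10R)-3-hydroxy-9-[(E)-3-methylpent-2-enoyloxy]eremophil-11-en-8-one | C=C(C)[C@@H]1C[C@]2(C)[C@@H](C)[C@H](O)CC[C@H]2[C@H](OC(=O)/C=C(\C)CC)C1=O | intermediate
13 | angelic acid [(Z)-2-methylbut-2-enoic acid] | C/C=C(/C)C(=O)O | starting material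
14 | angelic 2,4,6-trichlorobenzoic anhydride | C/C=C(/C)C(=O)OC(=O)c1c(Cl)cc(Cl)cc1Cl | intermediate
15 | CNP0301161.1, (3R,4R,5R,7S,9S,10R)-3-angeloyloxy-9-[(E)-3-methylpent-2-enoyloxy]eremophil-11-en-8-one | C=C(C)[C@@H]1C[C@]2(C)[C@@H](C)[C@H](OC(=O)/C(C)=C\C)CC[C@H]2[C@H](OC(=O)/C=C(\C)CC)C1=O | target

Total step count: 9
Longest linear sequence: 9 steps (1 to 15); the acids 10 and 13 are used as purchased.

Steps most likely to fail

1. Step 4. Oxygen transfer is steered only by the way 5 docks above the heme. Hydrogen abstraction may therefore occur at the allylic C1 methylene, at C2 or at the C13 methyl group, the isopropenyl double bond may be epoxidised, or the 3β hydrogen may be taken in place of the 3α hydrogen. The fallback sets out from 5 and returns at 12. The hydroxylation is moved to the end, onto a substrate in which C1 is no longer allylic and both polar groups sit at the ring B terminus, so that ring A is the only lipophilic end. Enone 5 is reduced and hydroxylated under the conditions of step 6, through the lithium enolate F1, to the 9α-hydroxy ketone F2. F2 is esterified with 10 under the conditions of step 7 to the keto ester F3. F3 is then offered to the P450 panel, and hydroxylation of its 3α C–H bond should give 12, from which step 9 follows. Steps 5 and 8 are not needed in this order.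

2. Step 3. Hydrogen abstraction may not stay at C8. Attack at C1 would give the 1-oxo isomer, a second oxidation of 5 would give the 9-ene-1,8-dione, and the doubly activated C7–H of the product may be oxidised or epimerised. The fallback sets out from 4 and returns at 5, and replaces the radical process by an ionic transposition. mCPBA (1 equiv, NaHCO3, CH2Cl2, −20 °C) should epoxidise the more electron-rich trisubstituted alkene from the α face to the 9α,10α-epoxide F4. Sodium benzeneselenolate (PhSeNa, made from (PhSe)2 and NaBH4, EtOH, 60 °C) opens F4 at the secondary C9 in the trans-diaxial sense to the hydroxy selenide F5. H2O2 (THF, 0 °C to rt) oxidises F5 to the selenoxide F6, whose syn elimination can only run toward C8 and gives the tertiary allylic alcohol F7. Pyridinium chlorochromate (C5H5NH[CrO3Cl], CH2Cl2, rt) then effects the oxidative 1,3-transposition of F7 to 5.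

3. Step 6. In the one-flask sequence the enolate may exchange protons with ketone formed by stray protonation, which costs regiocontrol and leads to over-reduction at C8. It may also add to the sulfonimine formed from the oxidant, and residual base may consume the oxaziridine. The fallback sets out from 7 and returns at 9. The enolate 8, made as in step 6, is silylated (Me3SiCl, Et3N, THF, 0 °C) and the trimethylsilyl enol ether F8 is isolated. Epoxidation of F8 with dimethyldioxirane (acetone, −78 °C), the first stage of a Rubottom oxidation, should occur at the electron-rich enol ether ahead of the isopropenyl group and again from the α face, to give the silyloxy epoxide F9. Citric acid in methanol opens and desilylates F9 to 9 without loss of the tert-butyldimethylsilyl ether.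

Further compounds
F1 | step 4 | lithium C8–C9 enolate of trans-fused (10α-H) eremophil-11-en-8-one | C=C(C)[C@@H]1C[C@]2(C)[C@@H](C)CCC[C@H]2C=C1[O-].[Li+]
F2 | step 4 | (4S,5R,7S,9S,10R)-9-hydroxyeremophil-11-en-8-one (9α-OH; trans-fused) | C=C(C)[C@@H]1C[C@]2(C)[C@@H](C)CCC[C@H]2[C@H](O)C1=O
F3 | step 4 | (4S,5R,7S,9S,10R)-9-[(E)-3-methylpent-2-enoyloxy]eremophil-11-en-8-one | C=C(C)[C@@H]1C[C@]2(C)[C@@H](C)CCC[C@H]2[C@H](OC(=O)/C=C(\C)CC)C1=O
F4 | step 3 | 9α,10α-epoxyeremophil-11-ene | C=C(C)[C@@H]1C[C@]2(C)[C@@H](C)CCC[C@]23O[C@@H]3C1
F5 | step 3 | 9β-(phenylselanyl)eremophil-11-en-10α-ol | C=C(C)[C@@H]1C[C@]2(C)[C@@H](C)CCC[C@@]2(O)[C@@H]([Se]c3ccccc3)C1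
F6 | step 3 | 9β-(phenylseleninyl)eremophil-11-en-10α-ol | C=C(C)[C@@H]1C[C@]2(C)[C@@H](C)CCC[C@@]2(O)[C@@H]([Se](=O)c3ccccc3)C1
F7 | step 3 | eremophila-8,11-dien-10α-ol | C=C(C)[C@@H]1C[C@]2(C)[C@@H](C)CCC[C@@]2(O)C=C1
F8 | step 6 | 3α-(tert-butyldimethylsilyloxy)-8-(trimethylsilyloxy)eremophila-8,11-diene (trans-fused; 10α-H) | C=C(C)[C@@H]1C[C@]2(C)[C@@H](C)[C@H](O[Si](C)(C)C(C)(C)C)CC[C@H]2C=C1O[Si](C)(C)C
F9 | step 6 | 3α-(tert-butyldimethylsilyloxy)-8α,9α-epoxy-8β-(trimethylsilyloxy)eremophil-11-ene (trans-fused; 10α-H) | C=C(C)[C@@H]1C[C@]2(C)[C@@H](C)[C@H](O[Si](C)(C)C(C)(C)C)CC[C@H]2[C@@H]3O[C@]13O[Si](C)(C)C
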